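## Structural features

The target is a planar 1‑methylindole: a benzene ring (C3a, C4, C5, C6, C7, C7a) fused along the C3a–C7a bond to a pyrrole ring (N1, C2, C3), with methyl on N1 and bromine on C3, C5 and C6. It has no stereocentre, so no stereocentres stand next to each other; the only one met on the way (C2 of 9 and 10) is racemic and disappears on aromatisation. The C5–Br and C6–Br bonds are ordinary aryl bromides, stable to acid, base and quinone oxidants but not to alkyllithiums, low‑valent transition metals or hydrogenolysis. The C3–Br bond sits on the enamine‑like carbon of the pyrrole ring and is the fragile group (acid, light, further halogenation at C2), so it belongs at the very end. The real difficulty is the vicinal 5,6‑dibromo pattern: electrophilic bromination of an indole goes to C3 and then C2, and on the benzo ring it is unselective, so both benzo bromines must arrive in a building block and survive every later step. The key step exploits the local symmetry of the benzo ring: with Br on C5 and C6 and H on C4 and C7 it has a mirror plane through the midpoints of C3a–C7a and C5–C6. The aryne 8, whose triple bond joins the future C3a and C7a, is therefore symmetric and can accept N1 on one carbon and C3 on the other in either sense with the same outcome. C2 is unsubstituted in the target, so the ester that the annulation needs there is a traceless activating group.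

## Logic of the disconnections

15 ⇒ 14. The C3–Br bond is cut first because C3 is the innately nucleophilic carbon of the pyrrole ring and this is the most labile bond of 15. The gain is that 14 carries only robust aryl bromides. The demand is a monobromination that stops before C2 is attacked.

14 ⇒ 13. A carboxyl group is put back on C2 (the C2–H bond is replaced by C2–CO2H). It is the residue of the acceptor that the ring‑forming step requires. The demand is a protodecarboxylation that leaves C5–Br and C6–Br alone.

13 ⇒ 11 (through 12). The N1–CH3 bond is cut and the acid is returned to its methyl ester. Methylation is placed here because the C2 ester acidifies N1–H, so a carbonate base suffices, and the following saponification uses the same basic medium in the same flask. The demand is alkylation on nitrogen only.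

11 ⇒ 10. The C2=C3 π bond is removed, restoring hydrogen on C2 and C3, because the annulation delivers the five‑membered ring at the dihydro level. The demand is a dehydrogenation compatible with a free N–H and two aryl bromides.

10 ⇒ 9. The N1–H is returned to the N1–CO2tBu carbamate. The carbamate is what makes nitrogen, and not carbon, the attacking atom in the annulation. It is chosen as tert‑butyl because acid removes it without risk to C–Br (a benzyl carbamate would call for hydrogenolysis).

9 ⇒ 6 + 7 (through 8). The N1–C7a and C3–C3a bonds are cut together. This removes the whole pyrrole ring in one operation and leaves a symmetric C6 unit and a purchasable C3N unit. The demand is an aryne generated without organometallics, addition of nitrogen before carbon, and ring closure faster than protonation of the aryl anion.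

6 ⇒ 2 (through 3, 4 and 5). The aryl C–Si bond and the O–S bond are cut. The skeleton of 6 is kept; the improvement lies in how it is reached. Iodine, not a third bromine, is the exchange handle, and silylation, exchange with O→C silyl shift and triflation are run in one flask. The demand is halogen–metal exchange at iodine only.

2 ⇒ 1. The C–I bond is cut. The hydroxyl group directs ortho, the para position is blocked, and one ortho site is hindered. The demand is mono‑iodination.

## Other disconnections considered

Alternative 1: The cut runs through C4–C5 and C6–C7, so the benzene ring would be built last on an intact N‑methylpyrrole. The pyrrole‑fused 2‑pyranone A1, generated in the flask, would add the diborylalkyne A2 across its diene termini in a Diels–Alder reaction, and decarboxylative retro‑[4+2] would give the bis(boronate) A3.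
- In its favour: the N‑methyl group is present from the start and no carboxyl group has to be removed later. The symmetric alkyne removes the regiochemical question just as the symmetric aryne does in the chosen plan; on this point the two are equal. After the key step only a twofold ipso‑bromodeboronation (arriving at 14) and step 8 would remain, two operations against five, which is better than the chosen plan.
- Against it: A1 is a reactive ortho‑quinodimethane equivalent that would need several steps from a pyrrole carrying adjacent formyl and carboxymethyl groups and is prone to dimerise. A2 is bulky, only weakly activated and expected to be a sluggish dienophile. Halodeboronation of two neighbouring boronates on an electron‑rich indole has to compete with protodeboronation and with attack at C2 and C3, so the number and position of the bromines are less secure than when they are carried as C–Br from 1.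
- Comparison: a concerted pericyclic step at high temperature stands against a polar annulation at room temperature. The overall length is expected to be similar, with more of it spent before the key step.

Alternative 2: The cut runs through C3a–C4 and C7–C7a. The electron‑poor thiophene dioxide A4 would add as the diene to the electron‑rich enecarbamate A5 (inverse electron demand), and cheletropic loss of the sulfonyl bridge would give the cis‑fused diene A6 as a racemate.
- In its favour: both bromines are brought in as C–Br and the diene is symmetric; on both points it is equal to the chosen plan. No organolithium ever meets an aryl bromide, which is better than step 2 of the chosen plan. No carboxyl group has to be removed.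
- Against it: A6 lies four hydrogens below the indole, so two dehydrogenations would be needed. On the way, double‑bond migration followed by dehydrobromination could delete one of the required bromines. Oxidation of the electron‑poor parent thiophene to A4 needs forcing oxidants, and dioxides of this kind dimerise. After aromatisation, carbamate removal, N‑methylation (arriving at 14) and step 8 would still follow.
- Comparison: the step count is expected to be about equal to the chosen plan. The chosen plan delivers the ring one oxidation level closer to the target and on a precedented substrate class.

Alternative 3: The cut is the C5–C6 bond. Heating the pyrrole‑fused enediyne A7 with the hydrogen‑atom donor A8 would bring about a Bergman cycloaromatisation. The two bromine‑bearing alkyne carbons join, the 1,4‑diradical at C4 and C7 takes up hydrogen, and the product A9 is identical with 14.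
- In its favour: it reaches 14 directly, one step from the target, with no protecting group and no carboxyl group; after the key step it is the shortest of all and better than the chosen plan. The positions of the bromines are unambiguous, equal to the chosen plan.
- Against it: fusion to a five‑membered ring splays the alkynes apart, so a high cyclisation temperature is expected. Bromoalkynes are labile to heat and to radicals, so abstraction of bromine and chain polymerisation threaten the diradical pathway. A7 would require a 2,3‑difunctionalised N‑methylpyrrole (the pattern pyrrole chemistry gives least willingly), two alkynylations under zerovalent palladium catalysis and a terminal bromination, all through unstable intermediates.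
- Comparison: a diradical process at high temperature stands against a polar one at room temperature. The chosen plan has more steps after its key step but fewer uncertain ones.

Key step: step 3

Remark: the target name is read as 3,5,6‑tribromo‑1‑methyl‑1H‑indole (methyl on N1), as its SMILES requires; 7 is bought; 9 and 10 are racemic, which does not matter because C2 becomes sp2 in step 5.

## Route

Step 1
Reactants: 1 3,4-dibromophenol
Product: 2 4,5-dibromo-2-iodophenol
Conditions: NIS (1.0 equiv), TsOH·H2O (10 mol %), MeCN, 0 °C → rt
Reagents that add atoms: N-iodosuccinimide, O=C1CCC(=O)N1I
Why: Electrophilic aromatic iodination; the hydroxyl group directs ortho/para, the para position carries bromine, and of the two ortho positions C2 is flanked by the C3 bromine, so iodine should enter at C6, while one equivalent of NIS at low temperature should hold back di-iodination.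

Step 2
Reactants: 2 4,5-dibromo-2-iodophenol
Product: 6 4,5-dibromo-2-(trimethylsilyl)phenyl trifluoromethanesulfonate, via silyl ether 3 (not isolated), via aryllithium 4 (not isolated), via lithium phenolate 5 (not isolated)
Conditions: HMDS, THF, reflux, then evaporate; n-BuLi (1.0 equiv), THF, −100 °C; Tf2O, −100 → −78 °C
Reagents that add atoms: hexamethyldisilazane, C[Si](C)(C)N[Si](C)(C)C; n-butyllithium, [Li]CCCC (lithium of 4 and 5 only); trifluoromethanesulfonic anhydride, O=S(=O)(OS(=O)(=O)C(F)(F)F)C(F)(F)F
Why: O-Silylation, then iodine–lithium exchange, which at −100 °C should far outrun bromine–lithium exchange; aryllithium 4 has no halogen ortho to lithium and so cannot eliminate to an aryne, but undergoes the 1,3 O→C silyl shift (retro-Brook rearrangement) to phenolate 5, which Tf2O traps on oxygen in the same flask.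

Step 3
Reactants: 6 4,5-dibromo-2-(trimethylsilyl)phenyl trifluoromethanesulfonate; 7 methyl 2-[(tert-butoxycarbonyl)amino]acrylate
Product: 9 1-tert-butyl 2-methyl 5,6-dibromoindoline-1,2-dicarboxylate (racemic), via 4,5-dibromobenzyne 8 (not isolated)
Conditions: TBAT (Bu4N[Ph3SiF2], 1.5 equiv), 7 (1.5 equiv), THF, 23 °C
Reagents that add atoms: none
Why: Fluoride from TBAT attacks the silicon of 6 and the adjacent triflate leaves, releasing the symmetric aryne 8 slowly at room temperature. The carbamate nitrogen of 7, the only acidic and nucleophilic site, adds to one aryne carbon (N1–C7a), and the ortho aryl anion so formed attacks the terminal CH2 of the 2-aminoacrylate in an intramolecular conjugate addition (C3–C3a), the single ring being closed in the 5-endo-trig mode. The resulting ester enolate takes a proton from a further molecule of 7, which hands the former N–H hydrogen to C2 and passes the nitrogen anion on to the next aryne. The closest known reaction type is the fluoride-induced aryne annulation of N-carbamoyl dehydroalanine esters to indoline-2-carboxylates, a formal [3+2] process. The new stereocentre C2 arises in this unselective protonation, so 9 is racemic, which is accepted because C2 becomes sp2 in step 5. Regioselectivity is not needed: 8 has a mirror plane through the midpoints of the triple bond and of the C(Br)–C(Br) bond, so either orientation places bromine on C5 and C6. Chemoselectivity is needed and is secured by the substrate: no bromine stands ortho to the aryne carbons, so the aryl anion cannot expel bromide to a second aryne, and the fluoride conditions contain no organolithium or low-valent metal that could attack C–Br. The carbamate, unlike a simple amide, keeps nitrogen and not the enamide carbon as the attacking atom.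

Step 4
Reactants: 9 1-tert-butyl 2-methyl 5,6-dibromoindoline-1,2-dicarboxylate (racemic)
Product: 10 methyl 5,6-dibromoindoline-2-carboxylate (racemic)
Conditions: TFA, CH2Cl2, 0 °C → rt; aq NaHCO3 work-up
Reagents that add atoms: none
Why: Acidolysis of the tert-butyl carbamate (loss of the tert-butyl cation, then decarboxylation of the carbamic acid); the methyl ester and the aryl bromides are inert to TFA, and the freed nitrogen lone pair prepares the ring for dehydrogenation.

Step 5
Reactants: 10 methyl 5,6-dibromoindoline-2-carboxylate (racemic)
Product: 11 methyl 5,6-dibromo-1H-indole-2-carboxylate
Conditions: DDQ (1.1 equiv), toluene, rt → 60 °C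
Reagents that add atoms: none
Why: Quinone dehydrogenation of an indoline: hydride transfer from the saturated ring to DDQ, assisted by the nitrogen lone pair, and proton loss give the aromatic pyrrole ring conjugated with the C2 ester; the C2 stereocentre disappears here.

Step 6
Reactants: 11 methyl 5,6-dibromo-1H-indole-2-carboxylate
Product: 13 5,6-dibromo-1-methyl-1H-indole-2-carboxylic acid, via N-methyl ester 12 (not isolated)
Conditions: K2CO3, MeI, DMSO, rt; then aq KOH, 50 °C; then HCl to pH 2
Reagents that add atoms: iodomethane, CI; potassium hydroxide, [K+].[OH-] (supplies the carboxyl OH oxygen)
Why: N-Alkylation of the indolyl anion (SN2 on MeI; the C2 ester acidifies N–H so that K2CO3 suffices and nitrogen is the only nucleophilic site), followed in the same flask by saponification of the methyl ester of 12; any ester re-formed by excess MeI is hydrolysed again.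

Step 7
Reactants: 13 5,6-dibromo-1-methyl-1H-indole-2-carboxylic acid
Product: 14 5,6-dibromo-1-methyl-1H-indole
Conditions: Ag2CO3 (10 mol %), AcOH (5 mol %), DMSO, 120 °C
Reagents that add atoms: none
Why: Silver-catalysed protodecarboxylation of a heteroaromatic carboxylic acid: the silver carboxylate extrudes carbon dioxide to a C2-silver indolyl that AcOH protonates; silver does not insert into aryl C–Br bonds, so both bromines should survive.

Step 8
Reactants: 14 5,6-dibromo-1-methyl-1H-indole
Product: 15 3,5,6-tribromo-1-methyl-1H-indole
Conditions: NBS (1.0 equiv), DMF, 0 °C, dark
Reagents that add atoms: N-bromosuccinimide, O=C1CCC(=O)N1Br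
Why: Electrophilic aromatic bromination at C3, the most nucleophilic carbon of the indole; the benzo ring is deactivated by its two bromines and C2 reacts only after C3, so one equivalent of NBS at 0 °C should stop at monobromination.

## Compound list

1 | 3,4-dibromophenol | Oc1ccc(Br)c(Br)c1 | starting material
2 | 4,5-dibromo-2-iodophenol | Oc1cc(Br)c(Br)cc1I | intermediate
3 | (4,5-dibromo-2-iodophenoxy)trimethylsilane | C[Si](C)(C)Oc1cc(Br)c(Br)cc1I | intermediate
4 | [4,5-dibromo-2-(trimethylsilyloxy)phenyl]lithium | C[Si](C)(C)Oc1cc(Br)c(Br)cc1[Li] | intermediate
5 | lithium 4,5-dibromo-2-(trimethylsilyl)phenolate | [Li+].[O-]c1cc(Br)c(Br)cc1[Si](C)(C)C | intermediate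
6 | 4,5-dibromo-2-(trimethylsilyl)phenyl trifluoromethanesulfonate | C[Si](C)(C)c1cc(Br)c(Br)cc1OS(=O)(=O)C(F)(F)F | intermediate
7 | methyl 2-[(tert-butoxycarbonyl)amino]acrylate | C=C(NC(=O)OC(C)(C)C)C(=O)OC | starting material
8 | 4,5-dibromobenzyne (1,2-dibromo-4,5-didehydrobenzene) | BrC1=CC#CC=C1Br | intermediate
9 | 1-tert-butyl 2-methyl 5,6-dibromoindoline-1,2-dicarboxylate (racemic) | COC(=O)C1Cc2cc(Br)c(Br)cc2N1C(=O)OC(C)(C)C | intermediate
10 | methyl 5,6-dibromoindoline-2-carboxylate (racemic) | COC(=O)C1Cc2cc(Br)c(Br)cc2N1 | intermediate
11 | methyl 5,6-dibromo-1H-indole-2-carboxylate | COC(=O)c1cc2cc(Br)c(Br)cc2[nH]1 | intermediate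
12 | methyl 5,6-dibromo-1-methyl-1H-indole-2-carboxylate | COC(=O)c1cc2cc(Br)c(Br)cc2n1C | intermediate
13 | 5,6-dibromo-1-methyl-1H-indole-2-carboxylic acid | Cn1c(C(=O)O)cc2cc(Br)c(Br)cc21 | intermediate
14 | 5,6-dibromo-1-methyl-1H-indole | Cn1ccc2cc(Br)c(Br)cc21 | intermediate
15 | 3,5,6-tribromo-1-methyl-1H-indole | Cn1cc(Br)c2cc(Br)c(Br)cc21 | target

## Step count and least certain steps

Total: 8 steps. Longest linear sequence: 8 steps (1 → 15); 7 is bought and enters at step 3.

Key step, step 3. The most likely failure is protonation of the aryl anion before the 5-endo closure, because the two bromines stabilise the carbanion and lower its nucleophilicity; consumption of the aryne by fluoride-promoted self-reaction is a second risk. The fallback sets out from 6 and returns at 14, giving up the conjugate-addition ring closure. The aryne 8 is generated from 6 with CsF in MeCN in the presence of N-(2,2-dimethoxyethyl)-4-methylbenzenesulfonamide, and N–H insertion should give N-(3,4-dibromophenyl)-N-(2,2-dimethoxyethyl)-4-methylbenzenesulfonamide F1. TiCl4 in hot toluene then closes C3–C3a by intramolecular Friedel–Crafts attack of the oxocarbenium ion with loss of methanol, giving 5,6-dibromo-1-tosyl-1H-indole F2. Closure para to the C3 bromine of the anilide is expected to be preferred over closure between nitrogen and bromine, but regiochemistry is then no longer guaranteed by symmetry, which is the price of this fallback. KOH in MeOH/THF removes the sulfonyl group to give 5,6-dibromo-1H-indole F3, and powdered KOH with MeI in DMSO methylates nitrogen to give 14, from which step 8 follows.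

Step 2. The most likely failure is bromine–lithium exchange or halogen scrambling alongside the iodine–lithium exchange, followed by elimination from an ortho-bromoaryllithium, and C-butylation by the alkyl iodide that is formed. The fallback sets out from 2 and returns at 6; it replaces lithium by magnesium and the intramolecular silyl shift by external silylation. 2 is protected with MOMCl and iPr2NEt as 1,2-dibromo-4-iodo-5-(methoxymethoxy)benzene F4. Iodine–magnesium exchange with iPrMgCl·LiCl at −40 °C (far more selective for iodide, and an arylmagnesium does not eliminate at this temperature) and quenching with TMSCl should give [4,5-dibromo-2-(methoxymethoxy)phenyl]trimethylsilane F5. ZnBr2 and n-PrSH in CH2Cl2 remove the acetal without the strong acid that could protodesilylate, giving 4,5-dibromo-2-(trimethylsilyl)phenol F6, and Tf2O with pyridine gives 6.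

Step 7. The most likely failure is incomplete extrusion of carbon dioxide, or heat- and acid-induced oligomerisation of the electron-rich product at 120 °C. The fallback sets out from 9 and returns at 14; it removes the carboxyl group through an azomethine ylide and not through a metal carboxylate. Hot 6 M aq HCl in dioxane cleaves the carbamate and the ester of 9 in one operation to racemic 5,6-dibromoindoline-2-carboxylic acid F7. Heating F7 with paraformaldehyde and catalytic benzoic acid in toluene should form the N-methylene iminium carboxylate, which loses carbon dioxide to an azomethine ylide. Protonation at the exocyclic carbon and loss of the C3 proton (a decarboxylative redox amination) would deliver 14 directly. This would also replace steps 4 to 6, but it is less certain than they are, because the indole formed may condense further with formaldehyde.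

Step 8. The most likely failure is over-bromination at C2, or acid-promoted decomposition and bromine migration in the electron-rich product. The fallback sets out from 13 and returns at 15; it uses the carboxyl group as a blocking group for C2. 13 is brominated with NBS in DMF at 0 °C to 3,5,6-tribromo-1-methyl-1H-indole-2-carboxylic acid F8, and the protodecarboxylation with Ag2CO3 and AcOH in DMSO is carried out last to give 15; the ortho bromine should, if anything, help the extrusion.

## Further compounds

F1 | step 3 | N-(3,4-dibromophenyl)-N-(2,2-dimethoxyethyl)-4-methylbenzenesulfonamide | Cc1ccc(cc1)S(=O)(=O)N(CC(OC)OC)c1ccc(Br)c(Br)c1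
F2 | step 3 | 5,6-dibromo-1-tosyl-1H-indole | Cc1ccc(cc1)S(=O)(=O)n1ccc2cc(Br)c(Br)cc21
F3 | step 3 | 5,6-dibromo-1H-indole | Brc1cc2cc[nH]c2cc1Br
F4 | step 2 | 1,2-dibromo-4-iodo-5-(methoxymethoxy)benzene | COCOc1cc(Br)c(Br)cc1I
F5 | step 2 | [4,5-dibromo-2-(methoxymethoxy)phenyl]trimethylsilane | COCOc1cc(Br)c(Br)cc1[Si](C)(C)C
F6 | step 2 | 4,5-dibromo-2-(trimethylsilyl)phenol | C[Si](C)(C)c1cc(Br)c(Br)cc1O
F7 | step 7 | 5,6-dibromoindoline-2-carboxylic acid (racemic) | OC(=O)C1Cc2cc(Br)c(Br)cc2N1
F8 | step 8 | 3,5,6-tribromo-1-methyl-1H-indole-2-carboxylic acid | Cn1c(C(=O)O)c(Br)c2cc(Br)c(Br)cc21
A1 | alternative 1 | 1-methylpyrano[3,4-b]pyrrol-5(1H)-one | CN1C=CC2=CC(=O)OC=C12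
A2 | alternative 1 | 1,2-bis(4,4,5,5-tetramethyl-1,3,2-dioxaborolan-2-yl)ethyne | CC1(C)OB(C#CB2OC(C)(C)C(C)(C)O2)OC1(C)C
A3 | alternative 1 | 1-methyl-5,6-bis(4,4,5,5-tetramethyl-1,3,2-dioxaborolan-2-yl)-1H-indole | Cn1ccc2cc(B3OC(C)(C)C(C)(C)O3)c(B3OC(C)(C)C(C)(C)O3)cc21
A4 | alternative 2 | 3,4-dibromothiophene 1,1-dioxide | O=S1(=O)C=C(Br)C(Br)=C1
A5 | alternative 2 | tert-butyl 2,3-dihydro-1H-pyrrole-1-carboxylate | CC(C)(C)OC(=O)N1CCC=C1
A6 | alternative 2 | tert-butyl cis-5,6-dibromo-2,3,3a,7a-tetrahydro-1H-indole-1-carboxylate (racemic, one enantiomer drawn) | CC(C)(C)OC(=O)N1CC[C@@H]2C=C(Br)C(Br)=C[C@H]12
A7 | alternative 3 | 2,3-bis(bromoethynyl)-1-methyl-1H-pyrrole | Cn1ccc(C#CBr)c1C#CBr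
A8 | alternative 3 | 1,4-cyclohexadiene | C1=CCC=CC1
A9 | alternative 3 | 5,6-dibromo-1-methyl-1H-indole (identical with 14) | Cn1ccc2cc(Br)c(Br)cc21
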